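## Analysis of the target

The target is a 21-membered macrocycle built from four units. Ring A is a 3-methoxy-4-hydroxy-5-aryloxyphenyl ring. Ring B is a para-phenylene joined to ring A through a diaryl ether oxygen. An (E)-propenamide runs from ring B to the nitrogen of a tryptamine, and the indole C5 oxygen closes the ring onto the chain C7–C8–C9 that hangs from ring A. The only two stereocentres are adjacent on that chain: C7, the benzylic secondary alcohol (R), and C8, which carries the indolyl ether oxygen and the C9 hydroxymethyl group (S). Drawn as a zigzag C9–C8–C7–ring A, the two oxygens are anti (erythro). The free phenol of ring A sits para to the C7 carbinol, so acid, oxidants or hot base can ionise C7 through a quinone methide and scramble it. The 5-oxyindole with its free N–H is easily oxidised, and the enamide alkene rules out hydrogenolysis. Three problems make the synthesis hard: the diaryl ether oxygen on ring A is flanked by the C4 oxygen, so a metal-mediated etherification there is hindered and electron-rich; a 21-membered ring has to be closed; and the erythro aryloxy alcohol has to be set in the absolute sense. The strategy rests on ring B: it carries only the ether oxygen at C1′ and the propenamide at C4′, with four unsubstituted CH positions. That is the pattern produced when a 2-pyrone substituted at C5 and a terminal aryloxyalkyne undergo [4+2] addition and lose the lactone bridge. The ring A oxygen can therefore be attached while its partner is still a two-carbon alkyne.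

## Retrosynthetic reasoning

**26 back to 24.** Only protecting groups are removed at the end. The ring A phenol stays an allyl ether until the last step (25), because with the phenol capped C7 cannot ionise towards a quinone methide. The allyl group leaves under neutral palladium catalysis; hydrogenolysis would reduce the enamide and acid would endanger C7. The C7 silyl ether of 24 is removed one step earlier.

**24 back to 23.** The C9 hydroxymethyl group is traced to the acyl carbon of an oxazolidinone imide. No skeletal bond is cut; the hydride reduction sets the oxidation level of C9 and removes the chiral auxiliary in the same operation.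

**23 back to 21 (through 22).** The macrocycle is opened at the C8–O bond to indole C5. This is the one ring bond that can be formed stereospecifically at an activated carbon: C8 in 21 carries a chloride next to the imide carbonyl, and the phenoxide 22 displaces it with inversion. Cutting the amide instead would force an intermolecular ether formation with extra nitrogen protection, and the diaryl ether is the hindered bond the plan avoids making by coupling. The open-chain precursor needs a syn chloride/oxygen pair, which an auxiliary aldol delivers; inversion turns it into the anti pair of the target. The forward step must close a 21-membered ring without enolising C8.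

**21 back to 16 and 18 (through 20 and 19).** The C7–C8 bond is cut because both stereocentres lie on it. The boron enolate 19 of chloroacetyl imide 18 adds to aldehyde 16 to set both centres in one step under auxiliary control. The C7 hydroxyl of 20 is silylated to give 21, so that base in the ring closure cannot trigger retro-aldol or epoxide formation.

**18 back to 17.** One N-acylation of the commercial auxiliary.

**16 back to 15.** The aldehyde is carried as a dimethyl acetal, because the steps that install the alkyne use an organolithium and the cycloaddition partner is sensitive to electrophiles.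

**15 back to 8 and 13 (through 14).** This is the central disconnection. Two carbon–carbon bonds of ring B are cut, C1′–C2′ and C5′–C6′. C1′ and C6′ then belong to the ynol ether 8, and C2′ to C5′ to the pyrone 13. The cut is made here because it leaves the ring A oxygen bonded only to an sp carbon, a bond that a phenol forms by addition–elimination without any metal. It also joins the ring A half and the tryptamine half in one convergent step, and the 1,4 pattern of ring B follows from the polarity of the two partners. The forward reaction must be a regioselective [4+2] addition followed by decarboxylation of the bridged adduct 14.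

**13 back to 11 and 12, and 11 back to 9.** The C5–vinyl bond of the pyrone is cut to bromide 12 and acrylamide 11, a palladium-catalysed vinylation. 11 comes from 9 by N-acryloylation (10) and O-silylation.

**8 back to 3 and 4 (through 6, 7 and 5), and 3 back to 1.** The ethynyl ether is traced through chloroalkyne 7 to dichlorovinyl ether 6, which comes from phenol 3 and the two-carbon unit 4 by way of 5. Phenol 3 comes from 1 by selective allylation of the more acidic 4-hydroxyl (2) and acetal formation.

## Alternatives that were turned down

**Alternative 1:** The C7–oxygen bond is cut, leading back to the 7-deoxy macrocycle A2, in which C8 is already set and C7 is a methylene. In the forward step a mild silver oxidant raises the para-hydroxybenzyl unit of A2 to the quinone methide oxidation level. An arylboronic acid condensed onto the C9 hydroxyl then delivers its B–OH oxygen to C7 through a six-membered ring, giving the cyclic phenylboronate A1, from which the diol is released. In its favour, it uses the fragile phenol as the activating group, needs no protecting group at C7 and no auxiliary, and derives C7 from C8 through a chair in which the C7 aryl and C8 aryloxy groups are both equatorial, which is the erythro isomer. On redox and protecting-group economy at C7 it is stronger than the chosen route. Against it, the oxidant must distinguish the ring A phenol from an equally electron-rich 5-alkoxyindole. The planar electrophilic methine has to form inside a 21-membered ring. External nucleophiles compete with the tether. And A2 still contains the hindered diaryl ether, the macrocycle and the C8 centre, none of which the key step helps to build. The chosen strategy spends more steps on protection, but it constructs ring B and the diaryl ether, keeps oxidants away from indole and phenol, and sets both centres by an auxiliary aldol before ring closure.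

**Alternative 2:** The indole bonds C3–C3a and N1–C2 are cut, which opens the pyrrole ring and the macrocycle together and leads to A4, an ortho-iodoaniline ether tethered through the whole chain to a triethylsilyl-capped alkyne. In the forward step zerovalent palladium with a bulky ferrocenyl bisphosphine inserts into the C–I bond in hot dilute solution, the alkyne inserts with the silyl-bearing carbon next to the metal, and C–N reductive elimination gives the macrocyclic 2-silylindole A3. It closes two rings at once with dependable regiochemistry, and the ring closure touches neither stereocentre; on that point it is stronger than the chosen route, which closes the ring at C8 itself. Against it, it rebuilds an indole that is commercially available intact. A4 must already hold the diaryl ether, the amide, both stereocentres and the aryl ether to the iodoaniline, all assembled linearly. The arylpalladium intermediate faces a conjugated enamide in the same molecule. Three silyl ethers and the C2 silane then have to be removed under fluoride or acid, which threaten C7. The chosen strategy uses the tryptamine unit as purchased, is shorter, and puts its risk into one thermal step that also solves the diaryl ether.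

**Alternative 3:** The same C8–O bond to indole C5 is cut as in the ring closure of the chosen route, but the electrophile is the five-membered cyclic sulfate A6 of a syn diol ester, with the ring A phenol as a pivalate. In the forward step a carbonate base in dilute polar solvent ionises the indole phenol, which opens the sulfate at C8 with inversion and closes the ring. The sulfate left on the C7 oxygen is hydrolysed in acidic work-up, giving the hydroxy ester A5. The diol can come from a catalytic asymmetric dihydroxylation, so chirality is catalytic and not stoichiometric. The cyclic sulfate is more reactive than a chloride and selective for the carbon next to the ester, and the C7 oxygen is masked by the sulfate itself. As a ring closure it is as strong as, or stronger than, the chloride displacement used here. Against it, neither the dihydroxylation nor the oxidation of the cyclic sulfite to the sulfate tolerates the indole, the enamide alkene or a free phenol. The sulfate would therefore have to be made early and carried through the diaryl ether formation and amide coupling, and it is too labile for that. The pivalate on a hindered phenol must later be cleaved by base or hydride, and ring B and the diaryl ether are not addressed at all. The chosen strategy keeps the inversion logic, makes the electrophile by an aldol that tolerates indole and alkenes, and adds the ring B construction.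

Key step: step 8

Assumption: C7 is the benzylic carbinol carbon, C8 the carbon bearing the indol-5-yloxy group and C9 the hydroxymethyl carbon; the target is read as (7R,8S), the anti (erythro) aryloxy alcohol.

Assumption: ionised forms of numbered compounds (phenoxides, the lithium acetylide of 8, lithiated 17) are treated as the numbered compound and carry no number of their own.

## Route

Step 1
Reactants: 1 5-hydroxyvanillin (3,4-dihydroxy-5-methoxybenzaldehyde)
Product: 2 4-(allyloxy)-3-hydroxy-5-methoxybenzaldehyde
Conditions: allyl bromide (1.05 equiv), Li2CO3 (1.1 equiv), DMF, 45 °C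
Reagents that add atoms: allyl bromide, C=CCBr
Why: Williamson etherification under monoanion control; the 4-hydroxyl, para to the formyl group, is the more acidic phenol, so one equivalent of a weak carbonate base should ionise and allylate it selectively and leave the 3-hydroxyl free for the ynol ether.

Step 2
Reactants: 2 4-(allyloxy)-3-hydroxy-5-methoxybenzaldehyde
Product: 3 2-(allyloxy)-5-(dimethoxymethyl)-3-methoxyphenol
Conditions: HC(OMe)3, MeOH, p-TsOH·H2O (cat.), rt; then Et3N
Reagents that add atoms: trimethyl orthoformate, COC(OC)OC; methanol, CO
Why: Acid-catalysed acetalisation driven by the orthoformate as water scavenger; the acetal masks the aldehyde against n-BuLi in step 4, and the amine quench lets the acid-labile electron-rich benzylic acetal survive isolation.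

Step 3
Reactants: 3 2-(allyloxy)-5-(dimethoxymethyl)-3-methoxyphenol; 4 trichloroethylene
Product: 6 2-(allyloxy)-1-[(E)-1,2-dichloroethenyloxy]-5-(dimethoxymethyl)-3-methoxybenzene, via dichloroacetylene 5 (not isolated)
Conditions: K2CO3 (2 equiv), DMF, 70 °C
Reagents that add atoms: none
Why: Base-mediated dehydrochlorination of 4 gives 5 at low stationary concentration, and the phenoxide of 3 adds to it in anti fashion to give the (E)-dichlorovinyl ether; this is the standard preparation of dichlorovinyl ethers from phenols and attaches the two-carbon unit to the hindered ring A oxygen without any metal.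

Step 4
Reactants: 6 2-(allyloxy)-1-[(E)-1,2-dichloroethenyloxy]-5-(dimethoxymethyl)-3-methoxybenzene
Product: 8 2-(allyloxy)-5-(dimethoxymethyl)-1-(ethynyloxy)-3-methoxybenzene (ring A ynol ether), via aryl chloroethynyl ether 7 (not isolated)
Conditions: n-BuLi (2.3 equiv), THF, −78 → −40 °C; then MeOH, −78 °C
Reagents that add atoms: none
Why: Deprotonation of the vinyl C–H and loss of LiCl give 7, chlorine–lithium exchange with the second equivalent gives the lithium acetylide of 8, and methanol protonates it (the standard dichlorovinyl ether to ynol ether elimination). At −78 °C these events should be much faster than attack of n-BuLi on the allyl ether or the acetal; 8 is kept cold in solution and used promptly because terminal aryl ynol ethers oligomerise on standing.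

Step 5
Reactants: 9 serotonin hydrochloride
Product: 10 N-[2-(5-hydroxy-1H-indol-3-yl)ethyl]prop-2-enamide
Conditions: acryloyl chloride (1.05 equiv), NaHCO3 (3 equiv), THF–H2O, 0 °C
Reagents that add atoms: acryloyl chloride, C=CC(=O)Cl
Why: Schotten–Baumann N-acylation; the primary amine freed by hydrogen carbonate is far more nucleophilic than the un-ionised phenol or the indole, so the amide should form chemoselectively at 0 °C before conjugate addition can compete.

Step 6
Reactants: 10 N-[2-(5-hydroxy-1H-indol-3-yl)ethyl]prop-2-enamide
Product: 11 N-{2-[5-(triisopropylsilyloxy)-1H-indol-3-yl]ethyl}prop-2-enamide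
Conditions: TIPSCl (1.2 equiv), imidazole (2.5 equiv), DMF, rt
Reagents that add atoms: triisopropylsilyl chloride, CC(C)[Si](Cl)(C(C)C)C(C)C
Why: Imidazole-promoted silylation of the only acidic hydroxyl; the indole and amide N–H groups do not silylate under these conditions. The bulky aryl silyl ether should survive the Heck coupling, 110 °C and the boron aldol, and can later be cleaved by fluoride in the presence of an alkyl silyl ether.

Step 7
Reactants: 11 N-{2-[5-(triisopropylsilyloxy)-1H-indol-3-yl]ethyl}prop-2-enamide; 12 5-bromo-2H-pyran-2-one
Product: 13 (E)-3-(2-oxo-2H-pyran-5-yl)-N-{2-[5-(triisopropylsilyloxy)-1H-indol-3-yl]ethyl}prop-2-enamide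
Conditions: Pd(OAc)2 (5 mol %), Bu4NCl (1 equiv), NaHCO3 (2.5 equiv), DMF, 70 °C
Reagents that add atoms: none
Why: Mizoroki–Heck coupling; zerovalent palladium adds to the alkenyl C–Br bond at pyrone C5, the acrylamide inserts at its unsubstituted carbon, and syn β-hydride elimination gives the E alkene. Phosphine-free conditions with an inorganic base are chosen because amines and strong nucleophiles open 2-pyrones.

Step 8
Reactants: 8 2-(allyloxy)-5-(dimethoxymethyl)-1-(ethynyloxy)-3-methoxybenzene (2 equiv); 13 (E)-3-(2-oxo-2H-pyran-5-yl)-N-{2-[5-(triisopropylsilyloxy)-1H-indol-3-yl]ethyl}prop-2-enamide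
Product: 15 (E)-3-{4-[2-(allyloxy)-5-(dimethoxymethyl)-3-methoxyphenoxy]phenyl}-N-{2-[5-(triisopropylsilyloxy)-1H-indol-3-yl]ethyl}prop-2-enamide, via bridged bicyclic lactone 14 (not isolated)
Conditions: toluene, BHT (cat.), 110 °C, sealed tube, argon
Reagents that add atoms: none
Why: This is an inverse-electron-demand Diels–Alder reaction followed by retro-Diels–Alder decarboxylation, the established way from acceptor-substituted 2-pyrones and electron-rich alkynes to benzenes. The ynol ether 8 is most nucleophilic at its terminal CH carbon, and pyrone 13 is most electrophilic at C6, the diene terminus conjugated both with the ring carbonyl (through C3=C4–C5=C6) and with the propenamide on C5; the terminal carbon therefore bonds to C6 in an asynchronous concerted [4+2] addition while the oxygen-bearing carbon bonds to C3. The bridged lactone 14 should not persist at this temperature: cycloreversion expels carbon dioxide and leaves aromatic ring B, which makes the sequence irreversible. Ring B is thus closed as a six-membered carbocycle by an intermolecular [4+2] cycloaddition that forms both new carbon–carbon bonds, C1′–C2′ and C5′–C6′. No stereocentre is created, since the two bridgehead centres of 14 vanish on aromatisation and the E enamide is untouched. The step needs para over meta regiochemistry and reaction at the pyrone diene rather than at the exocyclic C6=C5–CH=CH diene; the first follows from the matched polarisation, because C3 is para to C5, and the second from the s-cis geometry locked in the pyrone ring and from the aromatisation that only this mode allows. The phenol is silylated and the aldehyde is an acetal so that nothing in either partner can add to the ynol ether.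

Step 9
Reactants: 15 (E)-3-{4-[2-(allyloxy)-5-(dimethoxymethyl)-3-methoxyphenoxy]phenyl}-N-{2-[5-(triisopropylsilyloxy)-1H-indol-3-yl]ethyl}prop-2-enamide
Product: 16 (E)-3-{4-[2-(allyloxy)-5-formyl-3-methoxyphenoxy]phenyl}-N-{2-[5-(triisopropylsilyloxy)-1H-indol-3-yl]ethyl}prop-2-enamide
Conditions: PPTS (0.2 equiv), acetone–H2O (10:1), rt
Reagents that add atoms: water, O
Why: Mild acid-catalysed acetal hydrolysis; the electron-rich benzylic dimethyl acetal is cleaved under conditions that leave the aryl silyl ether, the allyl ether and the enamide untouched.

Step 10
Reactants: 17 (S)-4-benzyloxazolidin-2-one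
Product: 18 (S)-4-benzyl-3-(chloroacetyl)oxazolidin-2-one
Conditions: n-BuLi (1.0 equiv), THF, −78 °C; then ClCH2COCl (1.1 equiv), −78 → 0 °C
Reagents that add atoms: chloroacetyl chloride, ClCC(=O)Cl
Why: N-acylation of the lithiated oxazolidinone with an acid chloride, the standard preparation of acyl oxazolidinones; the low temperature prevents displacement of the chloride.

Step 11
Reactants: 16 (E)-3-{4-[2-(allyloxy)-5-formyl-3-methoxyphenoxy]phenyl}-N-{2-[5-(triisopropylsilyloxy)-1H-indol-3-yl]ethyl}prop-2-enamide; 18 (S)-4-benzyl-3-(chloroacetyl)oxazolidin-2-one
Product: 20 (E)-3-{4-[2-(allyloxy)-5-{(1R,2S)-3-[(4S)-4-benzyl-2-oxooxazolidin-3-yl]-2-chloro-1-hydroxy-3-oxopropyl}-3-methoxyphenoxy]phenyl}-N-{2-[5-(triisopropylsilyloxy)-1H-indol-3-yl]ethyl}prop-2-enamide (syn chlorohydrin), via (Z)-dibutylboron enolate 19 (not isolated)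
Conditions: 18 (1.6 equiv), Bu2BOTf (1.7 equiv), i-Pr2NEt (2.0 equiv), CH2Cl2, −78 → 0 °C; then 16, −78 → 0 °C; MeOH–pH 7 phosphate buffer, 0 °C
Reagents that add atoms: none
Why: Evans boron aldol; soft enolisation gives the Z enolate 19, which reacts through a chair Zimmerman–Traxler transition state with the imide carbonyls opposed, so the benzyl group of the (S) auxiliary blocks one enolate face. This should set the chloride carbon C8 as S and the carbinol C7 as R in a syn relation, the same sense as with propionyl imides, and haloacetyl imides are established substrates. The N–H groups of 16 are not acidic enough to quench the boron enolate, and the non-oxidative work-up spares the indole.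

Step 12
Reactants: 20 syn chlorohydrin
Product: 21 (E)-3-{4-[2-(allyloxy)-5-{(1R,2S)-3-[(4S)-4-benzyl-2-oxooxazolidin-3-yl]-1-(tert-butyldimethylsilyloxy)-2-chloro-3-oxopropyl}-3-methoxyphenoxy]phenyl}-N-{2-[5-(triisopropylsilyloxy)-1H-indol-3-yl]ethyl}prop-2-enamide
Conditions: TBSOTf (1.5 equiv), 2,6-lutidine (3 equiv), CH2Cl2, −40 → 0 °C
Reagents that add atoms: tert-butyldimethylsilyl triflate, CC(C)(C)[Si](C)(C)OS(=O)(=O)C(F)(F)F
Why: Silylation of the secondary alcohol with a silyl triflate and a hindered pyridine base; capping the C7 oxygen removes the pathways open to a β-hydroxy-α-chloro imide under base in the next step (retro-aldol and epoxide closure).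

Step 13
Reactants: 21 C7-silylated chloro imide
Product: 23 macrocyclic imide, (7R,8R): the 21-membered ring of the target with the (4S)-4-benzyl-2-oxooxazolidin-3-ylcarbonyl group on C8 in place of CH2OH, the C7 oxygen as tert-butyldimethylsilyl ether and the ring A phenol as allyl ether, via free indol-5-ol 22 (not isolated)
Conditions: CsF (3 equiv), DMF (0.002 M, slow addition of 21), 40 °C
Reagents that add atoms: none
Why: Fluoride cleaves the aryl silyl ether selectively (the alkyl silyl ether is far slower) and releases the caesium phenoxide of 22 slowly into dilute solution. There it displaces the chloride next to the imide carbonyl by SN2 with inversion, the same stereospecific Williamson displacement that phenoxides undergo with α-chloro esters; this closes the 21-membered ring and turns the syn chloride into the anti (7R,8R) aryl ether. The competing enolisation of the imide is disfavoured by allylic strain between the C8 substituents and the oxazolidinone in the conformation needed for deprotonation.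

Step 14
Reactants: 23 macrocyclic imide
Product: 24 (7R,8S) macrocyclic primary alcohol: C9 hydroxymethyl free, C7 oxygen as tert-butyldimethylsilyl ether, ring A phenol as allyl ether
Conditions: LiBH4 (3 equiv), MeOH (3 equiv), THF, 0 °C
Reagents that add atoms: none
Why: Reductive cleavage of the acyl oxazolidinone; LiBH4 attacks the more electrophilic exocyclic carbonyl, releases the auxiliary and gives the C9 primary alcohol, while the secondary cinnamamide and the silyl and allyl ethers are inert at 0 °C. The descriptor at C8 becomes S only because the priorities change.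

Step 15
Reactants: 24 C7-silylated macrocyclic alcohol
Product: 25 (7R,8S) macrocyclic 7,9-diol with the ring A phenol as allyl ether
Conditions: TBAF (3 equiv), AcOH (3 equiv), THF, 0 °C → rt
Reagents that add atoms: none
Why: Fluoride desilylation buffered with acetic acid; with the ring A phenol still allylated, C7 cannot ionise towards a quinone methide, so the benzylic silyl ether is removed without risk to the C7 configuration.

Step 16
Reactants: 25 allyl-protected macrocyclic diol
Product: 26 target CNP0276372.1, (7R,8S)
Conditions: Pd(PPh3)4 (5 mol %), morpholine (10 equiv), THF, rt, degassed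
Reagents that add atoms: none
Why: Tsuji–Trost deallylation; zerovalent palladium ionises the aryl allyl ether to a π-allyl complex and the phenoxide, and morpholine captures the allyl group. The conditions are neutral, non-reducing and non-oxidising, so the para-hydroxybenzylic alcohol, the enamide and the indole of the target should survive.

## Compound list

1 | 5-hydroxyvanillin | COc1cc(C=O)cc(O)c1O | starting material
2 | 4-(allyloxy)-3-hydroxy-5-methoxybenzaldehyde | COc1cc(C=O)cc(O)c1OCC=C | intermediate
3 | 2-(allyloxy)-5-(dimethoxymethyl)-3-methoxyphenol | COc1cc(C(OC)OC)cc(O)c1OCC=C | intermediate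
4 | trichloroethylene | ClC=C(Cl)Cl | starting material
5 | dichloroacetylene (not isolated) | ClC#CCl | intermediate
6 | 2-(allyloxy)-1-[(E)-1,2-dichloroethenyloxy]-5-(dimethoxymethyl)-3-methoxybenzene | COc1cc(C(OC)OC)cc(O/C(Cl)=C\Cl)c1OCC=C | intermediate
7 | 2-(allyloxy)-1-(chloroethynyloxy)-5-(dimethoxymethyl)-3-methoxybenzene (not isolated) | COc1cc(C(OC)OC)cc(OC#CCl)c1OCC=C | intermediate
8 | 2-(allyloxy)-5-(dimethoxymethyl)-1-(ethynyloxy)-3-methoxybenzene | COc1cc(C(OC)OC)cc(OC#C)c1OCC=C | intermediate
9 | serotonin hydrochloride | NCCc1c[nH]c2ccc(O)cc12.Cl | starting material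
10 | N-[2-(5-hydroxy-1H-indol-3-yl)ethyl]prop-2-enamide | C=CC(=O)NCCc1c[nH]c2ccc(O)cc12 | intermediate
11 | N-{2-[5-(triisopropylsilyloxy)-1H-indol-3-yl]ethyl}prop-2-enamide | C=CC(=O)NCCc1c[nH]c2ccc(O[Si](C(C)C)(C(C)C)C(C)C)cc12 | intermediate
12 | 5-bromo-2H-pyran-2-one | O=c1ccc(Br)co1 | starting material
13 | (E)-3-(2-oxo-2H-pyran-5-yl)-N-{2-[5-(triisopropylsilyloxy)-1H-indol-3-yl]ethyl}prop-2-enamide | O=c1ccc(/C=C/C(=O)NCCc2c[nH]c3ccc(O[Si](C(C)C)(C(C)C)C(C)C)cc23)co1 | intermediate
14 | (E)-3-{5-[2-(allyloxy)-5-(dimethoxymethyl)-3-methoxyphenoxy]-3-oxo-2-oxabicyclo[2.2.2]octa-5,7-dien-7-yl}-N-{2-[5-(triisopropylsilyloxy)-1H-indol-3-yl]ethyl}prop-2-enamide, racemic bridged lactone (not isolated) | O=C1OC2C=C(Oc3cc(C(OC)OC)cc(OC)c3OCC=C)C1C=C2/C=C/C(=O)NCCc1c[nH]c2ccc(O[Si](C(C)C)(C(C)C)C(C)C)cc12 | intermediate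
15 | (E)-3-{4-[2-(allyloxy)-5-(dimethoxymethyl)-3-methoxyphenoxy]phenyl}-N-{2-[5-(triisopropylsilyloxy)-1H-indol-3-yl]ethyl}prop-2-enamide | COc1cc(C(OC)OC)cc(Oc2ccc(/C=C/C(=O)NCCc3c[nH]c4ccc(O[Si](C(C)C)(C(C)C)C(C)C)cc34)cc2)c1OCC=C | intermediate
16 | (E)-3-{4-[2-(allyloxy)-5-formyl-3-methoxyphenoxy]phenyl}-N-{2-[5-(triisopropylsilyloxy)-1H-indol-3-yl]ethyl}prop-2-enamide | COc1cc(C=O)cc(Oc2ccc(/C=C/C(=O)NCCc3c[nH]c4ccc(O[Si](C(C)C)(C(C)C)C(C)C)cc34)cc2)c1OCC=C | intermediate
17 | (S)-4-benzyloxazolidin-2-one | O=C1N[C@@H](Cc2ccccc2)CO1 | starting material
18 | (S)-4-benzyl-3-(chloroacetyl)oxazolidin-2-one | O=C(CCl)N1C(=O)OC[C@@H]1Cc1ccccc1 | intermediate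
19 | (Z)-dibutylboron enolate of 18 (not isolated) | CCCCB(CCCC)O/C(=C\Cl)N1C(=O)OC[C@@H]1Cc1ccccc1 | intermediate
20 | syn aldol adduct, (2S,3R)-2-chloro-3-hydroxy acyl chain on the (4S) auxiliary | COc1cc([C@@H](O)[C@H](Cl)C(=O)N5C(=O)OC[C@@H]5Cc5ccccc5)cc(Oc2ccc(/C=C/C(=O)NCCc3c[nH]c4ccc(O[Si](C(C)C)(C(C)C)C(C)C)cc34)cc2)c1OCC=C | intermediate
21 | tert-butyldimethylsilyl ether of 20 at the C7 oxygen | COc1cc([C@@H](O[Si](C)(C)C(C)(C)C)[C@H](Cl)C(=O)N5C(=O)OC[C@@H]5Cc5ccccc5)cc(Oc2ccc(/C=C/C(=O)NCCc3c[nH]c4ccc(O[Si](C(C)C)(C(C)C)C(C)C)cc34)cc2)c1OCC=C | intermediate
22 | free indol-5-ol of 21 (not isolated) | COc1cc([C@@H](O[Si](C)(C)C(C)(C)C)[C@H](Cl)C(=O)N5C(=O)OC[C@@H]5Cc5ccccc5)cc(Oc2ccc(/C=C/C(=O)NCCc3c[nH]c4ccc(O)cc34)cc2)c1OCC=C | intermediate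
23 | (7R,8R) macrocyclic imide, C7 silyl ether, ring A allyl ether | COc1cc2cc(c1OCC=C)Oc1ccc(cc1)/C=C/C(=O)NCCc1c[nH]c3ccc(cc13)O[C@@H](C(=O)N4C(=O)OC[C@@H]4Cc4ccccc4)[C@@H]2O[Si](C)(C)C(C)(C)C | intermediate
24 | (7R,8S) macrocyclic C9 alcohol, C7 silyl ether, ring A allyl ether | COc1cc2cc(c1OCC=C)Oc1ccc(cc1)/C=C/C(=O)NCCc1c[nH]c3ccc(cc13)O[C@@H](CO)[C@@H]2O[Si](C)(C)C(C)(C)C | intermediate
25 | (7R,8S) macrocyclic 7,9-diol, ring A allyl ether | COc1cc2cc(c1OCC=C)Oc1ccc(cc1)/C=C/C(=O)NCCc1c[nH]c3ccc(cc13)O[C@@H](CO)[C@@H]2O | intermediate
26 | CNP0276372.1, (7R,8S) | COc1cc2cc(c1O)Oc1ccc(cc1)/C=C/C(=O)NCCc1c[nH]c3ccc(cc13)O[C@@H](CO)[C@@H]2O | target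

## Step count and the least certain steps

Total: 16 steps. Longest linear sequence: 12 steps (steps 1–4, 8, 9 and 11–16, from 1 to 26). Steps 5–7 and step 10 are side branches.

**Step 8 (key step).** The acceptor on the pyrone is only a vinylogous amide, so the cycloaddition may be slower than thermal oligomerisation or adventitious protonation of the terminal ynol ether. Some bonding in the meta sense, or addition across the exocyclic diene, would erode the yield further. Fallback: form the diaryl ether by copper-mediated arylation and attach the enamide afterwards. Phenol 3 and 4-iodophenylboronic acid under Chan–Lam conditions (Cu(OAc)2, pyridine, 4 Å sieves, CH2Cl2, air, rt) should give 2-(allyloxy)-5-(dimethoxymethyl)-1-(4-iodophenoxy)-3-methoxybenzene F1. A phosphine-free Heck coupling of F1 with acrylamide 11 (Pd(OAc)2, Bu4NCl, NaHCO3, DMF, 50 °C) then returns to the route at 15. This gives up the metal-free ether formation but performs the hindered coupling on the small phenol 3.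

**Step 13.** The phenoxide or fluoride may enolise the α-chloro imide, which would epimerise C8 or eliminate the C7 silyloxy group, and oligomers may form in place of the 21-membered ring. Fallback: close the same bond by a Mitsunobu reaction, which is neutral and passes through no enolate. Acylation of 17 with (triethylsilyloxy)acetyl chloride (n-BuLi, THF, −78 °C) would give (S)-4-benzyl-3-[(triethylsilyloxy)acetyl]oxazolidin-2-one F2. Its boron aldol with aldehyde 16 (Bu2BOTf, i-Pr2NEt, CH2Cl2) would give the syn (2S,3R) 3-hydroxy-2-(triethylsilyloxy) adduct F3, with the same facial sense as in step 11. TBSOTf and 2,6-lutidine would give the C7 tert-butyldimethylsilyl ether F4. Buffered fluoride (TBAF–AcOH, THF, 0 °C) would remove the aryl triisopropylsilyl and the triethylsilyl groups to give the C8 alcohol with free indol-5-ol F5. Mitsunobu ring closure (PPh3, DIAD, THF–toluene, high dilution) inverts C8 and returns to the route at 23.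

**Step 7.** The 2-pyrone may be opened by base at the temperature the Heck reaction needs, or may react as a diene with the acrylamide, and the indole may slow the catalyst. Fallback: make the pyrone–vinyl bond without base and build the enamide by metathesis. Stille coupling of 12 with tributyl(vinyl)stannane (Pd(PPh3)4, toluene, 90 °C) would give 5-vinyl-2H-pyran-2-one F6. Cross-metathesis of F6 with acrylamide 11 (second-generation Grubbs catalyst, CH2Cl2, 40 °C) should give the E enamide and return to the route at 13.

**Step 14.** The acyl carbonyl lies between an aryloxy carbon and a silyloxy carbon inside the macrocycle, so hydride may attack the ring carbonyl of the oxazolidinone instead, or the reduction may stall. Fallback: exchange the auxiliary for an ester before reducing. Methanolysis of 23 with MeOMgBr (from MeMgBr and MeOH, CH2Cl2–MeOH, 0 °C) would give the (7R,8R) macrocyclic methyl ester F7, which has a single carbonyl open to hydride; LiBH4 in THF at 0 °C then returns to the route at 24.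

## Further compounds

F1 | step 8 | 2-(allyloxy)-5-(dimethoxymethyl)-1-(4-iodophenoxy)-3-methoxybenzene | COc1cc(C(OC)OC)cc(Oc2ccc(I)cc2)c1OCC=C
F2 | step 13 | (S)-4-benzyl-3-[(triethylsilyloxy)acetyl]oxazolidin-2-one | CC[Si](CC)(CC)OCC(=O)N1C(=O)OC[C@@H]1Cc1ccccc1
F3 | step 13 | syn aldol adduct of 16 and F2, (2S,3R)-3-hydroxy-2-(triethylsilyloxy) acyl chain on the (4S) auxiliary | COc1cc([C@@H](O)[C@H](O[Si](CC)(CC)CC)C(=O)N5C(=O)OC[C@@H]5Cc5ccccc5)cc(Oc2ccc(/C=C/C(=O)NCCc3c[nH]c4ccc(O[Si](C(C)C)(C(C)C)C(C)C)cc34)cc2)c1OCC=C
F4 | step 13 | C7 tert-butyldimethylsilyl ether of F3 | COc1cc([C@@H](O[Si](C)(C)C(C)(C)C)[C@H](O[Si](CC)(CC)CC)C(=O)N5C(=O)OC[C@@H]5Cc5ccccc5)cc(Oc2ccc(/C=C/C(=O)NCCc3c[nH]c4ccc(O[Si](C(C)C)(C(C)C)C(C)C)cc34)cc2)c1OCC=C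
F5 | step 13 | C8 alcohol with free indol-5-ol, C7 tert-butyldimethylsilyl ether, (2S,3R) | COc1cc([C@@H](O[Si](C)(C)C(C)(C)C)[C@H](O)C(=O)N5C(=O)OC[C@@H]5Cc5ccccc5)cc(Oc2ccc(/C=C/C(=O)NCCc3c[nH]c4ccc(O)cc34)cc2)c1OCC=C
F6 | step 7 | 5-vinyl-2H-pyran-2-one | C=Cc1ccc(=O)oc1
F7 | step 14 | (7R,8R) macrocyclic methyl ester, C7 silyl ether, ring A allyl ether | COc1cc2cc(c1OCC=C)Oc1ccc(cc1)/C=C/C(=O)NCCc1c[nH]c3ccc(cc13)O[C@@H](C(=O)OC)[C@@H]2O[Si](C)(C)C(C)(C)C
A1 | alternative 1 | cyclic phenylboronate of the target across the C7 and C9 oxygens | COc1cc2cc(c1O)Oc1ccc(cc1)/C=C/C(=O)NCCc1c[nH]c3ccc(cc13)O[C@@H](COB(c4ccccc4)O5)[C@@H]25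
A2 | alternative 1 | 7-deoxy macrocycle, C8 configured as in the target | COc1cc2cc(c1O)Oc1ccc(cc1)/C=C/C(=O)NCCc1c[nH]c3ccc(cc13)O[C@@H](CO)C2
A3 | alternative 2 | macrocyclic 2-triethylsilylindole, oxygens silylated | COc1cc2cc(c1O[Si](C(C)C)(C(C)C)C(C)C)Oc1ccc(cc1)/C=C/C(=O)NCCc1c([Si](CC)(CC)CC)[nH]c3ccc(cc13)O[C@@H](CO[Si](C)(C)C(C)(C)C)[C@@H]2O[Si](C)(C)C(C)(C)C
A4 | alternative 2 | open-chain 2-iodoaniline ether tethered to the triethylsilyl alkyne, oxygens silylated | COc1cc(cc(c1O[Si](C(C)C)(C(C)C)C(C)C)Oc1ccc(cc1)/C=C/C(=O)NCCC#C[Si](CC)(CC)CC)[C@@H](O[Si](C)(C)C(C)(C)C)[C@H](CO[Si](C)(C)C(C)(C)C)Oc1ccc(N)c(I)c1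
A5 | alternative 3 | macrocyclic 7-hydroxy C9 methyl ester, ring A phenol as pivalate | COc1cc2cc(c1OC(=O)C(C)(C)C)Oc1ccc(cc1)/C=C/C(=O)NCCc1c[nH]c3ccc(cc13)O[C@@H](C(=O)OC)[C@@H]2O
A6 | alternative 3 | open-chain trans cyclic sulfate of the (2S,3R) diol methyl ester, free indol-5-ol, ring A pivalate | COc1cc(cc(c1OC(=O)C(C)(C)C)Oc1ccc(cc1)/C=C/C(=O)NCCc1c[nH]c2ccc(O)cc12)[C@H]1OS(=O)(=O)O[C@@H]1C(=O)OC
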